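Ring A (cyclopentane C1'–C5') is disconnected at its adjacent fully substituted carbons C1' (CH3 and ring B) and C2' (CMe2): two of their three methyl groups are added across a C1'=C2' enone double bond whose carbonyl is C5'. In one flask Me2CuLi places CH3 on C2' and iodomethane quaternises the C1' enolate anti to the C3' silyloxy group, creating both quaternary carbons and the C1' stereocentre. The precursor is a (4S)-4-silyloxy-3-methylcyclopent-2-enone carrying the ketal-protected cyclohexenyl ring B on its α-carbon, made by sp2–sp2 Suzuki coupling. Ring B is then hydrated, desymmetrised and halogenated, and the C3' oxygen is replaced by bromine.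

Key step: step 5

Locants: ring A = C1' (bears CH3 and ring B), C2' (CMe2), C3' (CHBr in the target), C4', C5' (CHOH); ring B = C1 (carbinol carbon bonded to C1'), C2, C3 (CHBr), C4 (CMeCl), C5, C6. The target is (1R,3S,4S)-3-bromo-1-[(1S,3S,5R)-3-bromo-5-hydroxy-1,2,2-trimethylcyclopentyl]-4-chloro-4-methylcyclohexan-1-ol; in its chair ring A is equatorial, C1–OH axial, and C3–Br and C4–Cl are both equatorial.

Remark: a one-step Br/Cl addition to alkene 29 would follow the trans-diaxial rule and give the diastereomer with Br trans to ring A, so steps 16–19 build the bromonium ion on the other face from a bromohydrin.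

Assumption: 1 is bought as the single (S) enantiomer. The sense of the amide in step 14 is taken from the 4-tert-butylcyclohexanone model ((R,R)-amide gives the (S)-enol derivative, which maps onto 27); the (S,S)-amide would be used if the ring A stereocentres reversed it.

Step 1
Reactants: 1 (4S)-4-(tert-butyldimethylsilyloxy)cyclopent-2-en-1-one; 2 methylmagnesium bromide
Product: 3 (3S,4S)-4-(tert-butyldimethylsilyloxy)-3-methyl-1-(trimethylsilyloxy)cyclopent-1-ene
Conditions: MeMgBr, CuI (10 mol %), Me3SiCl, THF, −78 °C; Et3N quench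
Reagents that add atoms: methylmagnesium bromide (C[Mg]Br); chlorotrimethylsilane (C[Si](C)(C)Cl)
Why: Copper-catalysed conjugate addition with in situ silylation of the enolate; CH3 enters C3 anti to the C4 silyloxy group (a centre flattened again in step 2) and the enol ether is fixed at C1=C2.

Step 2
Reactants: 3 (3S,4S)-4-(tert-butyldimethylsilyloxy)-3-methyl-1-(trimethylsilyloxy)cyclopent-1-ene
Product: 4 (4S)-4-(tert-butyldimethylsilyloxy)-3-methylcyclopent-2-en-1-one
Conditions: Pd(OAc)2 (10 mol %), O2 (1 atm), DMSO, 40 °C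
Reagents that add atoms: none
Why: Saegusa–Ito dehydrosilylation, in which the palladium enolate at C2 undergoes β-hydride elimination from C3 and returns the enone with the new 3-methyl group while the C4 stereocentre is untouched.

Step 3
Reactants: 4 (4S)-4-(tert-butyldimethylsilyloxy)-3-methylcyclopent-2-en-1-one
Product: 5 (4S)-4-(tert-butyldimethylsilyloxy)-2-iodo-3-methylcyclopent-2-en-1-one
Conditions: I2, pyridine, DMAP (cat.), CH2Cl2, rt
Reagents that add atoms: iodine (II)
Why: α-Iodination of an enone by the amine-mediated addition–iodination–elimination sequence (Johnson iodination), which tolerates the γ-silyloxy group and supplies the vinyl iodide for coupling.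

Step 4
Reactants: 5 (4S)-4-(tert-butyldimethylsilyloxy)-2-iodo-3-methylcyclopent-2-en-1-one; 6 2-(1,4-dioxaspiro[4.5]dec-7-en-8-yl)-4,4,5,5-tetramethyl-1,3,2-dioxaborolane
Product: 7 (4S)-4-(tert-butyldimethylsilyloxy)-3-methyl-2-(1,4-dioxaspiro[4.5]dec-7-en-8-yl)cyclopent-2-en-1-one
Conditions: PdCl2(dppf) (5 mol %), Ph3As, Cs2CO3, DMF/THF/H2O, rt
Reagents that add atoms: none
Why: Suzuki–Miyaura coupling of an α-iodoenone with an alkenyl boronate under mild base, so the hindered C1'–C1 bond is made between two sp2 carbons and the base-sensitive silyloxy enone survives.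

Step 5
Reactants: 7 (4S)-4-(tert-butyldimethylsilyloxy)-3-methyl-2-(1,4-dioxaspiro[4.5]dec-7-en-8-yl)cyclopent-2-en-1-one; 8 lithium dimethylcuprate; 9 iodomethane
Product: 12 (2S,4S)-4-(tert-butyldimethylsilyloxy)-2,3,3-trimethyl-2-(1,4-dioxaspiro[4.5]dec-7-en-8-yl)cyclopentan-1-one, via trimethylsilyl enol ether 10 (not isolated), via lithium enolate 11 (not isolated)
Conditions: Me2CuLi (2 equiv), Me3SiCl, THF, −78 → −30 °C; MeLi, −30 → 0 °C; MeI, DMPU, −40 → 0 °C
Reagents that add atoms: lithium dimethylcuprate ([Li+].C[Cu-]C); iodomethane (CI)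
Why: Me2CuLi, activated by Me3SiCl, transfers CH3 to the β-carbon C2' of the tetrasubstituted enone through a copper–alkene complex and is trapped as silyl enol ether 10; MeLi then releases the regiodefined lithium enolate 11, which iodomethane C-methylates at C1' by SN2. The closest known reaction type is the three-component conjugate addition–enolate alkylation of 4-silyloxycyclopentenones, and the cuprate addition/methylation of 2-aryl-3-methylcyclopentenones used for cuparene-type ketones. No ring is closed. The one new stereocentre, C1', is controlled by the C3' silyloxy group: C2' is now a symmetric CMe2, so the silyloxy group shields its own face of the planar enolate and iodomethane enters anti, leaving ring B cis to the silyloxy group (2S,4S). The step needs C- over O-methylation, α- over γ-attack of the cross-conjugated dienolate, and no enolate migration toward C4' (which would expel the silyloxy group); the soft electrophile, the fully substituted C2' and low temperature secure these.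

Step 6
Reactants: 12 (2S,4S)-4-(tert-butyldimethylsilyloxy)-2,3,3-trimethyl-2-(1,4-dioxaspiro[4.5]dec-7-en-8-yl)cyclopentan-1-one
Product: 13 (1R,2S,4S)-4-(tert-butyldimethylsilyloxy)-2,3,3-trimethyl-2-(1,4-dioxaspiro[4.5]dec-7-en-8-yl)cyclopentan-1-ol
Conditions: NaBH4, MeOH, 0 °C → rt
Reagents that add atoms: none
Why: Borohydride 1,2-reduction in which hydride attacks C5' from the face of the small C1' methyl group, anti to ring B and the C3' silyloxy group, giving C5'–OH cis to ring B; the ketone is removed before hydration so that no retro-aldol-prone β-hydroxy ketone is formed.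

Step 7
Reactants: 13 (1R,2S,4S)-4-(tert-butyldimethylsilyloxy)-2,3,3-trimethyl-2-(1,4-dioxaspiro[4.5]dec-7-en-8-yl)cyclopentan-1-ol
Product: 14 8-[(1S,3S,5R)-3-(tert-butyldimethylsilyloxy)-5-hydroxy-1,2,2-trimethylcyclopentyl]-1,4-dioxaspiro[4.5]decan-8-ol
Conditions: Mn(dpm)3 (10 mol %), PhSiH3, O2 (1 atm), i-PrOH, 0 °C → rt
Reagents that add atoms: dioxygen (O=O)
Why: Mukaiyama hydration (hydrogen-atom transfer to the trisubstituted alkene, O2 capture of the tertiary C1 radical) gives the Markovnikov tertiary alcohol; C1 is not yet stereogenic because ring B is still symmetric.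

Step 8
Reactants: 14 8-[(1S,3S,5R)-3-(tert-butyldimethylsilyloxy)-5-hydroxy-1,2,2-trimethylcyclopentyl]-1,4-dioxaspiro[4.5]decan-8-ol
Product: 15 8-[(1S,3S,5R)-3,5-dihydroxy-1,2,2-trimethylcyclopentyl]-1,4-dioxaspiro[4.5]decan-8-ol
Conditions: Bu4NF, THF, 40 °C
Reagents that add atoms: none
Why: Fluoride desilylation frees the C3' hydroxyl while the ketal and the other hydroxyls are inert.

Step 9
Reactants: 15 8-[(1S,3S,5R)-3,5-dihydroxy-1,2,2-trimethylcyclopentyl]-1,4-dioxaspiro[4.5]decan-8-ol
Product: 18 (3S,4R)-4-hydroxy-3-(8-hydroxy-1,4-dioxaspiro[4.5]decan-8-yl)-2,2,3-trimethylcyclopentan-1-one, via cyclic phenylboronate 16 (not isolated), via keto phenylboronate 17 (not isolated)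
Conditions: PhB(OH)2 (1.05 equiv), MgSO4, CH2Cl2, rt; Dess–Martin periodinane, 0 °C; then pinacol, rt
Reagents that add atoms: none
Why: Transient cyclic boronate protection of the C5'–OH/C1–OH 1,3-diol leaves only the C3' hydroxyl for Dess–Martin oxidation, and neutral transesterification with pinacol releases the β-hydroxy ketone without retro-aldol cleavage or elimination.

Step 10
Reactants: 18 (3S,4R)-4-hydroxy-3-(8-hydroxy-1,4-dioxaspiro[4.5]decan-8-yl)-2,2,3-trimethylcyclopentan-1-one
Product: 19 8-[(1S,3R,5R)-3,5-dihydroxy-1,2,2-trimethylcyclopentyl]-1,4-dioxaspiro[4.5]decan-8-ol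
Conditions: Me4NBH(OAc)3, MeCN/AcOH, −20 °C
Reagents that add atoms: none
Why: Evans–Saksena hydroxyl-directed reduction, in which the C5' alkoxyborohydride delivers hydride intramolecularly to the ring B face of the C3' ketone and gives the 1,3-anti diol with C3'–OH trans to ring B (external hydride would return the cis alcohol).

Step 11
Reactants: 19 8-[(1S,3R,5R)-3,5-dihydroxy-1,2,2-trimethylcyclopentyl]-1,4-dioxaspiro[4.5]decan-8-ol
Product: 23 8-[(1S,3S,5R)-3-bromo-5-hydroxy-1,2,2-trimethylcyclopentyl]-1,4-dioxaspiro[4.5]decan-8-ol, via cyclic phenylboronate 20 (not isolated), via C3' triflate 21 (not isolated), via C3' bromide boronate 22 (not isolated)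
Conditions: PhB(OH)2, MgSO4, CH2Cl2, rt; Tf2O, 2,6-lutidine, −78 → −20 °C; Bu4NBr, toluene, −20 °C → rt; then pinacol
Reagents that add atoms: tetrabutylammonium bromide (CCCC[N+](CCCC)(CCCC)CCCC.[Br-])
Why: Sulfonate displacement by SN2 with inversion at C3'; with the 1,3-diol masked as the non-nucleophilic boronate (no internal oxygen can attack C3'), only C3'–OH is triflated and bromide enters from the ring B face, setting C3'–Br cis to ring B and to the C5' oxygen.

Step 12
Reactants: 23 8-[(1S,3S,5R)-3-bromo-5-hydroxy-1,2,2-trimethylcyclopentyl]-1,4-dioxaspiro[4.5]decan-8-ol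
Product: 24 8-[(1S,3S,5R)-3-bromo-5-(tert-butyldimethylsilyloxy)-1,2,2-trimethylcyclopentyl]-1,4-dioxaspiro[4.5]decan-8-ol
Conditions: t-BuMe2SiOTf (1.1 equiv), 2,6-lutidine, CH2Cl2, −78 → 0 °C
Reagents that add atoms: tert-butyldimethylsilyl trifluoromethanesulfonate (CC(C)(C)[Si](C)(C)OS(=O)(=O)C(F)(F)F)
Why: O-Silylation with a silyl triflate selects the secondary C5' hydroxyl over the tertiary C1 hydroxyl (which must stay free to direct step 16) and gives an ether that tolerates the base, acid and cationic steps that follow.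

Step 13
Reactants: 24 8-[(1S,3S,5R)-3-bromo-5-(tert-butyldimethylsilyloxy)-1,2,2-trimethylcyclopentyl]-1,4-dioxaspiro[4.5]decan-8-ol
Product: 25 4-[(1S,3S,5R)-3-bromo-5-(tert-butyldimethylsilyloxy)-1,2,2-trimethylcyclopentyl]-4-hydroxycyclohexan-1-one
Conditions: PPTS, acetone/H2O, 50 °C
Reagents that add atoms: water (O)
Why: Mild acid-catalysed ketal hydrolysis unveils the C4 ketone without touching the silyl ether, the bromide or the tertiary alcohol; C1 is still non-stereogenic.

Step 14
Reactants: 25 4-[(1S,3S,5R)-3-bromo-5-(tert-butyldimethylsilyloxy)-1,2,2-trimethylcyclopentyl]-4-hydroxycyclohexan-1-one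
Product: 27 (4R)-4-[(1S,3S,5R)-3-bromo-5-(tert-butyldimethylsilyloxy)-1,2,2-trimethylcyclopentyl]-4-hydroxycyclohex-1-en-1-yl trifluoromethanesulfonate, via dilithium alkoxide enolate 26 (not isolated)
Conditions: lithium (R,R)-bis(1-phenylethyl)amide (2.2 equiv), LiCl, THF, −78 °C; then N-(5-chloro-2-pyridyl)bis(trifluoromethanesulfonimide), −78 → −20 °C
Reagents that add atoms: N-(5-chloropyridin-2-yl)bis(trifluoromethanesulfonimide) (FC(F)(F)S(=O)(=O)N(c1ccc(Cl)cn1)S(=O)(=O)C(F)(F)F)
Why: Enantiotopic-group-selective deprotonation of a 4,4-disubstituted cyclohexanone by a chiral lithium amide (Simpkins-type desymmetrisation) followed by enolate O-triflation; reagent-controlled removal of one axial α-proton places the double bond at C3=C4 and thereby sets C1 as R.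

Step 15
Reactants: 27 (4R)-4-[(1S,3S,5R)-3-bromo-5-(tert-butyldimethylsilyloxy)-1,2,2-trimethylcyclopentyl]-4-hydroxycyclohex-1-en-1-yl trifluoromethanesulfonate; 28 methylzinc chloride
Product: 29 (1R)-1-[(1S,3S,5R)-3-bromo-5-(tert-butyldimethylsilyloxy)-1,2,2-trimethylcyclopentyl]-4-methylcyclohex-3-en-1-ol
Conditions: MeZnCl (3 equiv), Pd(PPh3)4 (5 mol %), THF, 0 °C → rt
Reagents that add atoms: methylzinc chloride (C[Zn]Cl)
Why: Negishi methylation of the enol triflate (zerovalent-palladium-catalysed cross-coupling) installs the C4 methyl group without moving the double bond and tolerates the tertiary alcohol, the silyl ether and the hindered secondary bromide.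

Step 16
Reactants: 29 (1R)-1-[(1S,3S,5R)-3-bromo-5-(tert-butyldimethylsilyloxy)-1,2,2-trimethylcyclopentyl]-4-methylcyclohex-3-en-1-ol
Product: 30 the 3,4-epoxide of 29 with the epoxide oxygen cis to C1–OH
Conditions: VO(acac)2 (5 mol %), t-BuOOH, CH2Cl2, 0 °C → rt
Reagents that add atoms: tert-butyl hydroperoxide (CC(C)(C)OO)
Why: Hydroxyl-directed epoxidation of the homoallylic alcohol through a vanadium alkoxide–peroxide complex delivers oxygen to the face syn to the axial C1 hydroxyl, as with terpinen-4-ol.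

Step 17
Reactants: 30 the 3,4-epoxide of 29 with the epoxide oxygen cis to C1–OH
Product: 31 bromohydrin with tertiary C4–Br cis to ring A and axial C3–OH cis to C1–OH
Conditions: HBr (1.1 equiv, 33% in AcOH), CH2Cl2, −40 °C
Reagents that add atoms: hydrogen bromide (Br)
Why: Acid-mediated epoxide opening obeying the Fürst–Plattner trans-diaxial rule; with ring A equatorial, bromide attacks the tertiary C4 axially from the face opposite the epoxide (regiochemistry and conformation matched), giving axial C4–Br and axial C3–OH.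

Step 18
Reactants: 31 bromohydrin with tertiary C4–Br cis to ring A and axial C3–OH cis to C1–OH
Product: 33 C3 mesylate of 31 carrying a trimethylsilyl ether on the C1 oxygen, via C3 mesylate 32 (not isolated)
Conditions: MsCl, Et3N, CH2Cl2, −20 °C; then Me3SiOTf, 2,6-lutidine, −78 → 0 °C
Reagents that add atoms: methanesulfonyl chloride (CS(=O)(=O)Cl); trimethylsilyl trifluoromethanesulfonate (C[Si](C)(C)OS(=O)(=O)C(F)(F)F)
Why: O-Sulfonylation through sulfene picks the secondary C3 hydroxyl, and O-silylation then caps the tertiary C1 hydroxyl so that it cannot close a transannular C1–O–C4 ether when C4 becomes cationic in step 19.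

Step 19
Reactants: 33 C3 mesylate of 31 carrying a trimethylsilyl ether on the C1 oxygen
Product: 35 the target carrying a tert-butyldimethylsilyl ether on the C5' oxygen and a trimethylsilyl ether on the C1 oxygen, via diaxial 4-bromo-3-chloro isomer 34 (not isolated)
Conditions: Et4NCl (1.5 equiv), MeCN, 70 °C
Reagents that add atoms: tetraethylammonium chloride (CC[N+](CC)(CC)CC.[Cl-])
Why: Neighbouring-group substitution through a bromonium ion: the antiperiplanar tertiary C4 bromine expels mesylate to form the bromonium ion on the ring A face, chloride opens it at C4 or returns at C3 to give diaxial isomer 34, and on heating 34 should undergo the diaxial-to-diequatorial 1,2-dihalide interchange (dyotropic rearrangement, as in steroidal 5,6-dihalides) driven by the clash between axial C3–Cl and the C1 silyloxy group, so both channels converge on C4–Cl cis to the C1 oxygen and C3–Br cis to ring A.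

Step 20
Reactants: 35 the target carrying a tert-butyldimethylsilyl ether on the C5' oxygen and a trimethylsilyl ether on the C1 oxygen
Product: 36 (1R,3S,4S)-3-bromo-1-[(1S,3S,5R)-3-bromo-5-hydroxy-1,2,2-trimethylcyclopentyl]-4-chloro-4-methylcyclohexan-1-ol
Conditions: HF·pyridine, THF, 0 °C → rt
Reagents that add atoms: none
Why: Fluoride-mediated global desilylation removes both silyl ethers under mildly acidic conditions that leave the tertiary chloride and the two secondary bromides untouched.

Compound list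

1 | (4S)-4-(tert-butyldimethylsilyloxy)cyclopent-2-en-1-one | O=C1C[C@H](O[Si](C)(C)C(C)(C)C)C=C1 | starting material
2 | methylmagnesium bromide | C[Mg]Br | starting material
3 | (3S,4S)-4-(tert-butyldimethylsilyloxy)-3-methyl-1-(trimethylsilyloxy)cyclopent-1-ene (3,4-trans) | C[C@H]1C=C(O[Si](C)(C)C)C[C@@H]1O[Si](C)(C)C(C)(C)C | intermediate
4 | (4S)-4-(tert-butyldimethylsilyloxy)-3-methylcyclopent-2-en-1-one | CC1=CC(=O)C[C@@H]1O[Si](C)(C)C(C)(C)C | intermediate
5 | (4S)-4-(tert-butyldimethylsilyloxy)-2-iodo-3-methylcyclopent-2-en-1-one | CC1=C(I)C(=O)C[C@@H]1O[Si](C)(C)C(C)(C)C | intermediate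
6 | 2-(1,4-dioxaspiro[4.5]dec-7-en-8-yl)-4,4,5,5-tetramethyl-1,3,2-dioxaborolane | CC1(C)OB(OC1(C)C)C1=CCC2(CC1)OCCO2 | starting material
7 | (4S)-4-(tert-butyldimethylsilyloxy)-3-methyl-2-(1,4-dioxaspiro[4.5]dec-7-en-8-yl)cyclopent-2-en-1-one | CC1=C(C2=CCC3(CC2)OCCO3)C(=O)C[C@@H]1O[Si](C)(C)C(C)(C)C | intermediate
8 | lithium dimethylcuprate | [Li+].C[Cu-]C | starting material
9 | iodomethane | CI | starting material
10 | (4S)-4-(tert-butyldimethylsilyloxy)-5,5-dimethyl-1-(1,4-dioxaspiro[4.5]dec-7-en-8-yl)-2-(trimethylsilyloxy)cyclopent-1-ene (formed in situ) | CC1(C)[C@@H](O[Si](C)(C)C(C)(C)C)CC(O[Si](C)(C)C)=C1C1=CCC2(CC1)OCCO2 | intermediate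
11 | lithium enolate corresponding to 10 (formed in situ) | CC1(C)[C@@H](O[Si](C)(C)C(C)(C)C)CC([O-])=C1C1=CCC2(CC1)OCCO2.[Li+] | intermediate
12 | (2S,4S)-4-(tert-butyldimethylsilyloxy)-2,3,3-trimethyl-2-(1,4-dioxaspiro[4.5]dec-7-en-8-yl)cyclopentan-1-one | CC1(C)[C@@H](O[Si](C)(C)C(C)(C)C)CC(=O)[C@@]1(C)C1=CCC2(CC1)OCCO2 | intermediate
13 | (1R,2S,4S)-4-(tert-butyldimethylsilyloxy)-2,3,3-trimethyl-2-(1,4-dioxaspiro[4.5]dec-7-en-8-yl)cyclopentan-1-ol (C5'–OH cis to ring B) | CC1(C)[C@@H](O[Si](C)(C)C(C)(C)C)C[C@@H](O)[C@@]1(C)C1=CCC2(CC1)OCCO2 | intermediate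
14 | 8-[(1S,3S,5R)-3-(tert-butyldimethylsilyloxy)-5-hydroxy-1,2,2-trimethylcyclopentyl]-1,4-dioxaspiro[4.5]decan-8-ol | CC1(C)[C@@H](O[Si](C)(C)C(C)(C)C)C[C@@H](O)[C@@]1(C)C1(O)CCC2(CC1)OCCO2 | intermediate
15 | 8-[(1S,3S,5R)-3,5-dihydroxy-1,2,2-trimethylcyclopentyl]-1,4-dioxaspiro[4.5]decan-8-ol | CC1(C)[C@@H](O)C[C@@H](O)[C@@]1(C)C1(O)CCC2(CC1)OCCO2 | intermediate
16 | cyclic phenylboronate of 15 across the C5' and C1 oxygens, C3'–OH free (formed in situ) | CC1(C)[C@@H](O)C[C@H]2OB(c3ccccc3)OC3(CCC4(CC3)OCCO4)[C@@]12C | intermediate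
17 | C3' ketone of boronate 16 (formed in situ) | CC1(C)C(=O)C[C@H]2OB(c3ccccc3)OC3(CCC4(CC3)OCCO4)[C@@]12C | intermediate
18 | (3S,4R)-4-hydroxy-3-(8-hydroxy-1,4-dioxaspiro[4.5]decan-8-yl)-2,2,3-trimethylcyclopentan-1-one | CC1(C)C(=O)C[C@@H](O)[C@@]1(C)C1(O)CCC2(CC1)OCCO2 | intermediate
19 | 8-[(1S,3R,5R)-3,5-dihydroxy-1,2,2-trimethylcyclopentyl]-1,4-dioxaspiro[4.5]decan-8-ol (C3'–OH trans to ring B) | CC1(C)[C@H](O)C[C@@H](O)[C@@]1(C)C1(O)CCC2(CC1)OCCO2 | intermediate
20 | cyclic phenylboronate of 19 across the C5' and C1 oxygens (formed in situ) | CC1(C)[C@H](O)C[C@H]2OB(c3ccccc3)OC3(CCC4(CC3)OCCO4)[C@@]12C | intermediate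
21 | C3' trifluoromethanesulfonate of 20 (formed in situ) | CC1(C)[C@H](OS(=O)(=O)C(F)(F)F)C[C@H]2OB(c3ccccc3)OC3(CCC4(CC3)OCCO4)[C@@]12C | intermediate
22 | C3' bromide (cis to ring B) still carrying the phenylboronate (formed in situ) | CC1(C)[C@@H](Br)C[C@H]2OB(c3ccccc3)OC3(CCC4(CC3)OCCO4)[C@@]12C | intermediate
23 | 8-[(1S,3S,5R)-3-bromo-5-hydroxy-1,2,2-trimethylcyclopentyl]-1,4-dioxaspiro[4.5]decan-8-ol | CC1(C)[C@@H](Br)C[C@@H](O)[C@@]1(C)C1(O)CCC2(CC1)OCCO2 | intermediate
24 | 8-[(1S,3S,5R)-3-bromo-5-(tert-butyldimethylsilyloxy)-1,2,2-trimethylcyclopentyl]-1,4-dioxaspiro[4.5]decan-8-ol | CC1(C)[C@@H](Br)C[C@@H](O[Si](C)(C)C(C)(C)C)[C@@]1(C)C1(O)CCC2(CC1)OCCO2 | intermediate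
25 | 4-[(1S,3S,5R)-3-bromo-5-(tert-butyldimethylsilyloxy)-1,2,2-trimethylcyclopentyl]-4-hydroxycyclohexan-1-one | CC1(C)[C@@H](Br)C[C@@H](O[Si](C)(C)C(C)(C)C)[C@@]1(C)C1(O)CCC(=O)CC1 | intermediate
26 | dilithium C1 alkoxide / C3=C4 enolate of 25 (formed in situ) | CC1(C)[C@@H](Br)C[C@@H](O[Si](C)(C)C(C)(C)C)[C@@]1(C)[C@@]1([O-])CCC([O-])=CC1.[Li+].[Li+] | intermediate
27 | (4R)-4-[(1S,3S,5R)-3-bromo-5-(tert-butyldimethylsilyloxy)-1,2,2-trimethylcyclopentyl]-4-hydroxycyclohex-1-en-1-yl trifluoromethanesulfonate | CC1(C)[C@@H](Br)C[C@@H](O[Si](C)(C)C(C)(C)C)[C@@]1(C)[C@@]1(O)CCC(OS(=O)(=O)C(F)(F)F)=CC1 | intermediate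
28 | methylzinc chloride | C[Zn]Cl | starting material
29 | (1R)-1-[(1S,3S,5R)-3-bromo-5-(tert-butyldimethylsilyloxy)-1,2,2-trimethylcyclopentyl]-4-methylcyclohex-3-en-1-ol | CC1(C)[C@@H](Br)C[C@@H](O[Si](C)(C)C(C)(C)C)[C@@]1(C)[C@@]1(O)CCC(C)=CC1 | intermediate
30 | 3,4-epoxide of 29, epoxide oxygen cis to C1–OH | CC1(C)[C@@H](Br)C[C@@H](O[Si](C)(C)C(C)(C)C)[C@@]1(C)[C@@]1(O)CC[C@]2(C)O[C@@H]2C1 | intermediate
31 | bromohydrin: C4–Br axial and cis to ring A, C3–OH axial and cis to C1–OH | CC1(C)[C@@H](Br)C[C@@H](O[Si](C)(C)C(C)(C)C)[C@@]1(C)[C@@]1(O)CC[C@@](C)(Br)[C@H](O)C1 | intermediate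
32 | C3 methanesulfonate of 31 (formed in situ) | CC1(C)[C@@H](Br)C[C@@H](O[Si](C)(C)C(C)(C)C)[C@@]1(C)[C@@]1(O)CC[C@@](C)(Br)[C@H](OS(C)(=O)=O)C1 | intermediate
33 | C3 methanesulfonate, C1 trimethylsilyl ether | CC1(C)[C@@H](Br)C[C@@H](O[Si](C)(C)C(C)(C)C)[C@@]1(C)[C@@]1(O[Si](C)(C)C)CC[C@@](C)(Br)[C@H](OS(C)(=O)=O)C1 | intermediate
34 | diaxial isomer: C4–Br cis to ring A, C3–Cl cis to the C1 oxygen (formed in situ) | CC1(C)[C@@H](Br)C[C@@H](O[Si](C)(C)C(C)(C)C)[C@@]1(C)[C@@]1(O[Si](C)(C)C)CC[C@@](C)(Br)[C@H](Cl)C1 | intermediate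
35 | target as its C5' tert-butyldimethylsilyl and C1 trimethylsilyl ether | CC1(C)[C@@H](Br)C[C@@H](O[Si](C)(C)C(C)(C)C)[C@@]1(C)[C@@]1(O[Si](C)(C)C)CC[C@](C)(Cl)[C@@H](Br)C1 | intermediate
36 | (1R,3S,4S)-3-bromo-1-[(1S,3S,5R)-3-bromo-5-hydroxy-1,2,2-trimethylcyclopentyl]-4-chloro-4-methylcyclohexan-1-ol | CC1(C)[C@@H](Br)C[C@@H](O)[C@@]1(C)[C@@]1(O)CC[C@](C)(Cl)[C@@H](Br)C1 | target

Total step count: 20. Longest linear sequence: 20 steps (1 → 36; boronate 6 and the methyl donors 2, 8, 9, 28 are purchased or made in the flask from commercial reagents).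

Steps most likely to fail

1. Step 19. What may go wrong: chloride returns only at the secondary carbon and the diaxial-to-diequatorial halogen interchange stalls, or the bromonium ion loses a proton or Br+ (elimination, halogen scrambling). Fallback, from 29 back to 36: hydroxy alkene 29 would be treated with N-bromosuccinimide in MeCN. Only the bromonium ion on the face opposite the axial C1–OH can be captured by that hydroxyl through a boat, which should give the bridged C1–O–C4 bromo ether F4 with C3–Br already cis to ring A and the C4 oxygen on the face required for chlorine. BCl3 at −78 °C would then cleave the C4–O bond with help from the antiperiplanar C3–Br and return chloride from boron on the same face (net retention at C4), giving the C5' silyl ether of the target F5. HF·pyridine would then give 36.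

2. Step 11. What may go wrong: ionisation of the neopentyl-type triflate (Wagner–Meerwein shift, elimination) outruns backside attack from the crowded face. Fallback, from 18 back to 23: ketone 18 would be condensed with hydrazine to hydrazone F2 and converted with bromine and a guanidine base (Barton vinyl halide synthesis) into the C3'=C4' vinyl bromide F3. The double bond would then be reduced by hydrogen-atom transfer (Mn(dpm)3, PhSiH3, t-BuOOH, i-PrOH). The α-bromo radical at C3' should take its hydrogen on the open face anti to ring B, leaving Br cis to ring B and giving 23 without any substitution at C3'.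

3. Step 5. What may go wrong: conjugate addition at the fully substituted, silyloxy-flanked β-carbon is slow, or the enolate methylation suffers O-methylation, proton transfer with loss of the silyloxy group, or poor face selectivity. Fallback, from 10 back to 12: silyl enol ether 10 would be isolated and its electron-rich C5'=C1' double bond cyclopropanated with Et2Zn/CH2I2 (Furukawa–Simmons–Smith, anti to the C3' silyloxy group) to give siloxycyclopropane F1. Opening with K2CO3 in MeOH cleaves the C5'–CH2 bond and turns the cyclopropane methylene into the C1' methyl group of 12.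

Further compounds

F1 | step 5 | siloxycyclopropane from 10: cyclopropane fused at C5'–C1' with its CH2 trans to the C3' silyloxy group | CC1(C)[C@@H](O[Si](C)(C)C(C)(C)C)C[C@]2(O[Si](C)(C)C)C[C@]12C1=CCC3(CC1)OCCO3
F2 | step 11 | C3' hydrazone of 18 | CC1(C)C(=NN)C[C@@H](O)[C@@]1(C)C1(O)CCC2(CC1)OCCO2
F3 | step 11 | C3'=C4' vinyl bromide (Br on C3') from F2 | CC1(C)C(Br)=C[C@@H](O)[C@@]1(C)C1(O)CCC2(CC1)OCCO2
F4 | step 19 | bridged C1–O–C4 ether (7-oxabicyclo[2.2.1]heptane) from 29 with C3–Br anti to the ether oxygen | CC1(C)[C@@H](Br)C[C@@H](O[Si](C)(C)C(C)(C)C)[C@@]1(C)[C@]12CC[C@](C)(O1)[C@@H](Br)C2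
F5 | step 19 | target as its C5' tert-butyldimethylsilyl ether | CC1(C)[C@@H](Br)C[C@@H](O[Si](C)(C)C(C)(C)C)[C@@]1(C)[C@@]1(O)CC[C@](C)(Cl)[C@@H](Br)C1
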